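**Assumption:** the target, [2-hydroxy-4,6-dimethoxy-3,5-bis(3-methylbut-2-en-1-yl)phenyl](phenyl)methanone, has no stereocentre and no E/Z element, so it is made as the single achiral compound drawn. The new step (used in steps 1 and 2) is a proposal and has not been run.

## Retrosynthetic overview

- The target comes from double O-methylation of 2,4,6-trihydroxy-3,5-diprenylbenzophenone at the 4-OH and at one of the two equivalent ortho-OH groups; the last OH stays hydrogen-bonded to the ketone.
- Each C-prenyl group is traced back to an aryl 1,1-dimethylallyl ether on O-4, which delivers a normal prenyl group to the neighbouring carbon by an aromatic Claisen [3,3] shift.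
- The key bond is therefore the tertiary C–O bond of that ether, made by branch-selective hydroaryloxylation of isoprene. O-4 is set free again after each shift, so the sequence is run twice.
- The starting material is catalogue 2,4,6-trihydroxybenzophenone. No ring is formed; both benzene rings come intact from it.

## Route

**Step 1**
Reactants: 1 2,4,6-trihydroxybenzophenone; 2 isoprene (2-methylbuta-1,3-diene)
Product: 4 2,4,6-trihydroxy-3-(3-methylbut-2-en-1-yl)benzophenone, via 4-O-(2-methylbut-3-en-2-yl) ether 3 (not isolated)
Conditions: 2 (10 equiv), Pd2(dba)3 (2.5 mol%), Xantphos (6 mol%), PhMe, 0 °C, sealed tube; vent, SiO2 plug; PhMe, 110 °C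
Reagents that add atoms: isoprene, C=CC(C)=C
Why: Proposed new method: the acidic, non-chelated 4-OH protonates the zerovalent palladium–isoprene complex at C-1 to give a divalent (1,1-dimethylallyl)palladium aryloxide tight ion pair, which in toluene collapses under kinetic control at the more substituted allyl terminus to the tertiary ether 3 (the chelating bisphosphine suppresses diene telomerisation, and removing palladium before heating prevents reversal), after which a thermal aromatic Claisen rearrangement moves the group to the equivalent C-3/C-5 position as a normal prenyl group; the closest known reactions are the palladium-catalysed equilibrium addition of phenols to 1,3-dienes and the Tsuji–Trost O-reverse-prenylation of phenols with 2-methylbut-3-en-2-yl carbonates, neither shown for isoprene at the tertiary carbon on a free acylphloroglucinol.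

**Step 2**
Reactants: 4 2,4,6-trihydroxy-3-(3-methylbut-2-en-1-yl)benzophenone; 2 isoprene
Product: 6 2,4,6-trihydroxy-3,5-bis(3-methylbut-2-en-1-yl)benzophenone, via 4-O-(2-methylbut-3-en-2-yl) ether 5 (not isolated)
Conditions: 2 (15 equiv), Pd2(dba)3 (2.5 mol%), Xantphos (6 mol%), PhMe, 0 °C to rt, sealed tube; vent, SiO2 plug; PhMe, 110 °C
Reagents that add atoms: isoprene, C=CC(C)=C
Why: Proposed new method: the same zerovalent-palladium hydroaryloxylation of isoprene (closest known type: palladium-catalysed phenol addition to 1,3-dienes and Tsuji–Trost tert-prenyl ether formation) now acts on the regenerated 4-OH, and the Claisen rearrangement of 5 can only end at the one free ortho carbon C-5; an ether formed at O-6 would give the same product, while one at O-2 has no free ortho position and reverts through the reversible palladium ionisation.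

**Step 3**
Reactants: 6 2,4,6-trihydroxy-3,5-bis(3-methylbut-2-en-1-yl)benzophenone; 7 dimethyl sulfate
Product: 8 [2-hydroxy-4,6-dimethoxy-3,5-bis(3-methylbut-2-en-1-yl)phenyl](phenyl)methanone
Conditions: Me2SO4 (2.1 equiv), K2CO3 (2.5 equiv), acetone, reflux
Reagents that add atoms: dimethyl sulfate, COS(=O)(=O)OC
Why: Williamson-type phenol O-methylation takes the most acidic 4-OH and then one of the two equivalent ortho-OH groups, and stops there because the remaining OH is locked in a strong hydrogen bond to the ketone and flanked by prenyl and benzoyl; the hard electrophile favours O- over dearomatising C-methylation, and the prenyl alkenes are inert.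

## Compound list

1 | (phenyl)(2,4,6-trihydroxyphenyl)methanone (2,4,6-trihydroxybenzophenone) | O=C(c1ccccc1)c1c(O)cc(O)cc1O | starting material
2 | isoprene (2-methylbuta-1,3-diene) | C=CC(C)=C | starting material
3 | {2,6-dihydroxy-4-[(2-methylbut-3-en-2-yl)oxy]phenyl}(phenyl)methanone | O=C(c1ccccc1)c1c(O)cc(OC(C)(C)C=C)cc1O | intermediate
4 | [2,4,6-trihydroxy-3-(3-methylbut-2-en-1-yl)phenyl](phenyl)methanone | CC(C)=CCc1c(O)cc(O)c(C(=O)c2ccccc2)c1O | intermediate
5 | {2,6-dihydroxy-3-(3-methylbut-2-en-1-yl)-4-[(2-methylbut-3-en-2-yl)oxy]phenyl}(phenyl)methanone | CC(C)=CCc1c(OC(C)(C)C=C)cc(O)c(C(=O)c2ccccc2)c1O | intermediate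
6 | [2,4,6-trihydroxy-3,5-bis(3-methylbut-2-en-1-yl)phenyl](phenyl)methanone | CC(C)=CCc1c(O)c(CC=C(C)C)c(O)c(C(=O)c2ccccc2)c1O | intermediate
7 | dimethyl sulfate | COS(=O)(=O)OC | starting material
8 | [2-hydroxy-4,6-dimethoxy-3,5-bis(3-methylbut-2-en-1-yl)phenyl](phenyl)methanone | COc1c(CC=C(C)C)c(O)c(C(=O)c2ccccc2)c(OC)c1CC=C(C)C | target

## Summary

Total step count: 3. Longest linear sequence: 3 steps (1 → 4 → 6 → 8).

**Steps most likely to fail**

**Step 1 (new hydroaryloxylation).** The risks are reversibility of the addition, isoprene telomerisation, attack at the linear terminus or at ring carbon, and poor discrimination between the three hydroxyls. The fallback uses known chemistry and sets out from 1. Copper-catalysed O-propargylation with 3-chloro-3-methylbut-1-yne (K2CO3, KI, CuI cat., acetone, 50 °C) gives {2,6-dihydroxy-4-[(2-methylbut-3-yn-2-yl)oxy]phenyl}(phenyl)methanone F1. Semi-hydrogenation (H2, 1 atm, Pd/CaCO3 poisoned with Pb(OAc)2, quinoline, EtOAc, rt) then gives the tertiary allyl ether. The fallback comes back to the route at 3, which is heated in toluene as in step 1 to give 4.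

**Step 2 (same new method on the more crowded 4-OH next to a prenyl group).** The extra risks are slow tertiary ether formation and a Claisen shift with only one free ortho position. The fallback uses known chemistry, sets out from 4 and changes the handle. Me2SO4 (2.1 equiv), K2CO3, acetone gives [2-hydroxy-4,6-dimethoxy-3-(3-methylbut-2-en-1-yl)phenyl](phenyl)methanone F2; the hydroxyl wedged between prenyl and benzoyl is expected to stay chelated and unmethylated. O-alkylation of that hydroxyl with 1-bromo-3-methylbut-2-ene (K2CO3, DMF, 60 °C) gives the linear prenyl ether {4,6-dimethoxy-3-(3-methylbut-2-en-1-yl)-2-[(3-methylbut-2-en-1-yl)oxy]phenyl}(phenyl)methanone F3. Heating (PhNEt2, 190 °C) triggers a para-Claisen–Cope sequence: both ortho positions are blocked, so two consecutive [3,3] shifts place an unrearranged prenyl group para to the oxygen, at C-5. The fallback comes back to the route at 8.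

**Step 3 (stopping cleanly at the dimethyl ether).** The risks are under-methylation and over-methylation. The fallback sets out from 6. Exhaustive methylation (Me2SO4, 4 equiv, K2CO3, DMF, 60 °C) gives [2,4,6-trimethoxy-3,5-bis(3-methylbut-2-en-1-yl)phenyl](phenyl)methanone F4. Chelation-controlled mono-demethylation of one of the two equivalent ortho-methoxy groups (MgI2·OEt2, 1.5 equiv, PhMe, 60 °C; aqueous work-up) leaves the para-methoxy group and the prenyl alkenes untouched. The fallback comes back to the route at 8.

## Further compounds

F1 | step 1 | {2,6-dihydroxy-4-[(2-methylbut-3-yn-2-yl)oxy]phenyl}(phenyl)methanone | O=C(c1ccccc1)c1c(O)cc(OC(C)(C)C#C)cc1O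
F2 | step 2 | [2-hydroxy-4,6-dimethoxy-3-(3-methylbut-2-en-1-yl)phenyl](phenyl)methanone | COc1cc(OC)c(C(=O)c2ccccc2)c(O)c1CC=C(C)C
F3 | step 2 | {4,6-dimethoxy-3-(3-methylbut-2-en-1-yl)-2-[(3-methylbut-2-en-1-yl)oxy]phenyl}(phenyl)methanone | COc1cc(OC)c(C(=O)c2ccccc2)c(OCC=C(C)C)c1CC=C(C)C
F4 | step 3 | [2,4,6-trimethoxy-3,5-bis(3-methylbut-2-en-1-yl)phenyl](phenyl)methanone | COc1c(CC=C(C)C)c(OC)c(C(=O)c2ccccc2)c(OC)c1CC=C(C)C
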